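**Retrosynthetic overview**

1. The two esters go on last: target ⇐ 3α,4α-diol 17 (angelate on the secondary C3–OH, then acetate on the tertiary C4–OH).
2. Ring B (C5–C6–C7–C8–C9–C10) ⇐ two-carbon radical ring expansion of the cis-fused cyclobutanol 14. Its four-membered ring is C5–C8–C9–C10 and C8 carries OH and a 3-methylbut-1-en-2-yl group (the future C7 and C6). The C8–C5 bond breaks and C5–C6 closes 6-endo.
3. Enabling feature: the strained cyclobutane C5/C8/C9/C10 fused cis to ring A, with a tertiary carbinol and an α-branched vinyl group on C8. The cis-1,3 pair 4β-methyl/10β-methyl on ring A holds the C9 tether axial, which should deliver the cis ring fusion.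
4. 14 ⇐ cyclobutanone 9 + a vinyllithium from a Shapiro reaction; 9 ⇐ methylenecyclobutane 3 by ring-A work (C3 hydroxylation, C4 methylation, redox inversion at C3, acetonide, ozonolysis).
5. 3 ⇐ enantioselective [2+2] photocycloaddition of 3-methylcyclohex-2-enone with allene. Order of rings: ring A (purchased), cyclobutane, ring B by expansion.

Key step: step 10

Remark: eudesmane locants of the target are used for all intermediates (ring A = C1–C5, C10; ring B = C5–C10; β = face of the C10 methyl). The configurations drawn at C3 of 4 and 5 and at C8 of 14 are the expected ones but are inconsequential, since both centres are erased later.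

**Step 1**
Reactants: 1 3-methylcyclohex-2-en-1-one; 2 propa-1,2-diene (allene)
Product: 3 (1S,6R)-6-methyl-8-methylidenebicyclo[4.2.0]octan-2-one
Conditions: AlBr3-activated chiral oxazaborolidine (from an α,α-diarylprolinol and 2,4,6-trifluorophenylboronic acid, 50 mol %, enantiomer chosen for the (1S,6R) adduct), excess 2, CH2Cl2, −75 °C, hν 366 nm
Reagents that add atoms: none
Why: Proposed new method: the AlBr3-activated oxazaborolidine binds the enone carbonyl, red-shifts its absorption so that only the complex is excited at 366 nm and shields one face, and the triplet should bond first from its α-carbon to the central allene carbon (allyl radical) and then close at the β-carbon, giving the head-to-head, necessarily cis-fused adduct with C5 and C10 set by the catalyst; the closest known reaction types are the chiral-Lewis-acid-catalysed enantioselective intermolecular [2+2] photocycloaddition of 3-alkylcyclohex-2-enones with simple alkenes such as ethylene and the uncatalysed head-to-head enone–allene photocycloaddition.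

**Step 2**
Reactants: 3 (1S,6R)-6-methyl-8-methylidenebicyclo[4.2.0]octan-2-one
Product: 4 (1S,3S,6R)-3-hydroxy-6-methyl-8-methylidenebicyclo[4.2.0]octan-2-one
Conditions: KN(SiMe3)2, THF, −78 °C; 3-phenyl-2-(phenylsulfonyl)oxaziridine, −78 °C; aq. NH4Cl
Reagents that add atoms: 3-phenyl-2-(phenylsulfonyl)oxaziridine, O=S(=O)(c1ccccc1)N1OC1c1ccccc1
Why: Kinetic deprotonation at the unhindered C3 methylene (rather than the tertiary, cyclobutane-bound C5–H) followed by enolate hydroxylation with the N-sulfonyloxaziridine from the convex β face should give the α-hydroxy ketone.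

**Step 3**
Reactants: 4 (1S,3S,6R)-3-hydroxy-6-methyl-8-methylidenebicyclo[4.2.0]octan-2-one
Product: 5 (1S,2S,3S,6R)-2,6-dimethyl-8-methylidenebicyclo[4.2.0]octane-2,3-diol
Conditions: MeMgBr, anhydrous CeCl3, THF, −78 °C; aq. NH4Cl
Reagents that add atoms: methylmagnesium bromide, C[Mg]Br
Why: Organocerium 1,2-addition (weakly basic, so the acidic C5–H is left alone) should occur on the convex β face of the cis-bicyclo[4.2.0]octanone, anti to the cyclobutane, setting C4 as 4β-methyl/4α-OH.

**Step 4**
Reactants: 5 (1S,2S,3S,6R)-2,6-dimethyl-8-methylidenebicyclo[4.2.0]octane-2,3-diol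
Product: 6 (1S,2S,6R)-2-hydroxy-2,6-dimethyl-8-methylidenebicyclo[4.2.0]octan-3-one
Conditions: IBX (2-iodoxybenzoic acid), DMSO, rt
Reagents that add atoms: none
Why: IBX oxidation converts the secondary alcohol of a 1,2-diol into the α-ketol without glycol cleavage and leaves the tertiary alcohol and the exocyclic alkene untouched.

**Step 5**
Reactants: 6 (1S,2S,6R)-2-hydroxy-2,6-dimethyl-8-methylidenebicyclo[4.2.0]octan-3-one
Product: 7 (1S,2S,3R,6R)-2,6-dimethyl-8-methylidenebicyclo[4.2.0]octane-2,3-diol
Conditions: NaBH4, MeOH, −20 to 0 °C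
Reagents that add atoms: none
Why: Borohydride reduction by axial attack on the β face, anti to the axial 4α-OH, should give the equatorial 3α-alcohol and hence the 3α,4α-cis-diol.

**Step 6**
Reactants: 7 (1S,2S,3R,6R)-2,6-dimethyl-8-methylidenebicyclo[4.2.0]octane-2,3-diol
Product: 8 3α,4α-O-isopropylidene derivative of 7
Conditions: 2,2-dimethoxypropane, PPTS (cat.), CH2Cl2, rt
Reagents that add atoms: 2,2-dimethoxypropane, COC(C)(C)OC
Why: Acid-catalysed transketalization of a cis-1,2-diol gives the acetonide under conditions mild enough for the methylenecyclobutane.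

**Step 7**
Reactants: 8 3α,4α-O-isopropylidene derivative of 7
Product: 9 cyclobutanone (C8=O in place of C8=CH2 of 8)
Conditions: O3, CH2Cl2, −78 °C; Me2S, −78 °C to rt
Reagents that add atoms: ozone, [O-][O+]=O
Why: Ozonolysis of the 1,1-disubstituted alkene with reductive work-up unmasks the cyclobutanone, and the acetonide is inert to ozone.

**Step 8**
Reactants: 10 3-methylbutan-2-one; 11 2,4,6-triisopropylbenzenesulfonohydrazide
Product: 12 (E)-3-methylbutan-2-one 2,4,6-triisopropylbenzenesulfonylhydrazone
Conditions: MeOH, HCl (cat.), rt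
Reagents that add atoms: none
Why: Hydrazone condensation places the sulfonamide nitrogen syn to the methyl group, as the following Shapiro reaction requires.

**Step 9**
Reactants: 12 (E)-3-methylbutan-2-one 2,4,6-triisopropylbenzenesulfonylhydrazone; 9 cyclobutanone
Product: 14 tertiary cyclobutanol bearing OH and 3-methylbut-1-en-2-yl on C8, via 3-methylbut-1-en-2-yllithium 13 (not isolated)
Conditions: n-BuLi (2 equiv), THF, −78 to 0 °C; then 9, −78 °C; aq. NH4Cl
Reagents that add atoms: none
Why: The Shapiro reaction deprotonates the methyl group syn to the sulfonamide and, after loss of sulfinate and N2, gives the 1,1-disubstituted vinyllithium, which adds 1,2 to the strained, poorly enolizable cyclobutanone.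

**Step 10**
Reactants: 14 tertiary cyclobutanol
Product: 16 3α,4α-O-isopropylidenedioxy-5βH-eudesman-8-one (7β-isopropyl), via 7-epi-ketone 15 (not isolated)
Conditions: [Ir(dF(CF3)ppy)2(5,5′-d(CF3)bpy)]PF6 (2 mol %, trivalent iridium photocatalyst), 2,4,6-collidine, CH2Cl2, blue LEDs, rt; then DBU, rt
Reagents that add atoms: none
Why: The excited trivalent iridium photocatalyst and collidine remove the O–H hydrogen of 14 by proton-coupled electron transfer, and the cyclobutyloxy radical undergoes strain-driven β-scission of C8–C5 (the bond that gives the more substituted, secondary ring radical), unveiling C8 as an α-isopropyl vinyl ketone tethered through C9 to C10. The closest known reaction type is the photocatalytic proton-coupled-electron-transfer ring expansion of 1-alkenylcycloalkanols to ring-enlarged (n+2) ketones, together with the oxidative ring expansion of 1-arylcyclobutanols to 1-tetralones. Ring B closes by 6-endo-trig attack of the C5 radical on the unsubstituted enone terminus C6 (5-exo attack at the fully substituted C7 is disfavoured sterically and electronically), and the resulting tertiary α-keto radical is reduced by divalent iridium and protonated. C5 is re-set by the substrate: the tether sits on the α face of C10 and reaches C5 only from that face while C9 is axial, whereas trans fusion needs C9 equatorial and would force the C4 and C10 methyl groups 1,3-diaxial, so the cis (5β-H) fusion should result. C7 is set thermodynamically by DBU, which converts the kinetic epimer into the equatorial 7β-isopropyl ketone. The step needs C8–C5 rather than C8–C9 scission and ring closure before hydrogen-atom quench of the hindered C5 radical; ring strain, radical substitution and a thiol-free medium secure both.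

**Step 11**
Reactants: 16 3α,4α-O-isopropylidenedioxy-5βH-eudesman-8-one
Product: 17 3α,4α-dihydroxy-5βH-eudesman-8-one
Conditions: AcOH/H2O 4:1, 45 °C
Reagents that add atoms: none
Why: Mild acid hydrolysis cleaves the acetonide without ionizing the tertiary alcohol, and C7 stays in its thermodynamic configuration.

**Step 12**
Reactants: 17 3α,4α-dihydroxy-5βH-eudesman-8-one; 18 angelic acid
Product: 20 3α-angeloyloxy-4α-hydroxy-5βH-eudesman-8-one, via angelic 2,4,6-trichlorobenzoic anhydride 19 (not isolated)
Conditions: 18, 2,4,6-trichlorobenzoyl chloride, Et3N, toluene, rt; then 17, 80 °C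
Reagents that add atoms: none
Why: Yamaguchi-type mixed-anhydride esterification without nucleophilic catalyst acylates the equatorial secondary C3–OH selectively over the axial tertiary C4–OH and is the established way to keep the Z-geometry of angelates.

**Step 13**
Reactants: 20 3α-angeloyloxy-4α-hydroxy-5βH-eudesman-8-one
Product: 21 3α-angeloyloxy-4α-acetoxy-5βH-eudesman-8-one
Conditions: Ac2O, Sc(OTf)3 (cat.), MeCN, −20 °C
Reagents that add atoms: acetic anhydride, CC(=O)OC(C)=O
Why: Lewis-acid-catalysed acetylation with Sc(OTf)3 acylates hindered tertiary alcohols at low temperature, which should avoid base-mediated angeloyl migration and Z-to-E isomerization.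

**Compound list**

1 | 3-methylcyclohex-2-en-1-one | CC1=CC(=O)CCC1 | starting material
2 | propa-1,2-diene (allene) | C=C=C | starting material
3 | (1S,6R)-6-methyl-8-methylidenebicyclo[4.2.0]octan-2-one (cis-fused, cyclobutane on the α face) | O=C1CCC[C@]2(C)CC(=C)[C@@H]21 | intermediate
4 | (1S,3S,6R)-3-hydroxy-6-methyl-8-methylidenebicyclo[4.2.0]octan-2-one (3β-OH) | O[C@H]1CC[C@]2(C)CC(=C)[C@@H]2C1=O | intermediate
5 | (1S,2S,3S,6R)-2,6-dimethyl-8-methylidenebicyclo[4.2.0]octane-2,3-diol (3β,4α-diol, 4β-methyl) | O[C@H]1CC[C@]2(C)CC(=C)[C@@H]2[C@]1(C)O | intermediate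
6 | (1S,2S,6R)-2-hydroxy-2,6-dimethyl-8-methylidenebicyclo[4.2.0]octan-3-one (C3 ketone, 4α-OH) | O=C1CC[C@]2(C)CC(=C)[C@@H]2[C@]1(C)O | intermediate
7 | (1S,2S,3R,6R)-2,6-dimethyl-8-methylidenebicyclo[4.2.0]octane-2,3-diol (3α,4α-cis-diol) | O[C@@H]1CC[C@]2(C)CC(=C)[C@@H]2[C@]1(C)O | intermediate
8 | acetonide of 7 (3α,4α-O-isopropylidene) | CC1(C)O[C@@H]2CC[C@]3(C)CC(=C)[C@@H]3[C@]2(C)O1 | intermediate
9 | cyclobutanone (C8=O) with 3α,4α-acetonide | CC1(C)O[C@@H]2CC[C@]3(C)CC(=O)[C@@H]3[C@]2(C)O1 | intermediate
10 | 3-methylbutan-2-one | CC(=O)C(C)C | starting material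
11 | 2,4,6-triisopropylbenzenesulfonohydrazide | CC(C)c1cc(C(C)C)c(S(=O)(=O)NN)c(C(C)C)c1 | starting material
12 | (E)-3-methylbutan-2-one 2,4,6-triisopropylbenzenesulfonylhydrazone | CC(C)/C(C)=N/NS(=O)(=O)c1c(C(C)C)cc(C(C)C)cc1C(C)C | intermediate
13 | 3-methylbut-1-en-2-yllithium (not isolated) | [Li]C(=C)C(C)C | intermediate
14 | cis-fused cyclobutanol, C8 bearing OH (toward ring A) and 3-methylbut-1-en-2-yl (exo), 3α,4α-acetonide | CC1(C)O[C@@H]2CC[C@]3(C)C[C@@](O)(C(=C)C(C)C)[C@@H]3[C@]2(C)O1 | intermediate
15 | 7-epi-ketone (7α-isopropyl epimer of 16, not isolated) | CC1(C)O[C@@H]2CC[C@]3(C)CC(=O)[C@H](C(C)C)C[C@@H]3[C@]2(C)O1 | intermediate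
16 | 3α,4α-O-isopropylidenedioxy-5βH-eudesman-8-one (7β-isopropyl, cis-decalin) | CC1(C)O[C@@H]2CC[C@]3(C)CC(=O)[C@@H](C(C)C)C[C@@H]3[C@]2(C)O1 | intermediate
17 | (3R,4S,5S,7R,10R)-3α,4α-dihydroxy-5βH-eudesman-8-one | O[C@@H]1CC[C@]2(C)CC(=O)[C@@H](C(C)C)C[C@@H]2[C@]1(C)O | intermediate
18 | angelic acid, (Z)-2-methylbut-2-enoic acid | C/C=C(/C)C(=O)O | starting material
19 | angelic 2,4,6-trichlorobenzoic anhydride (not isolated) | C/C=C(/C)C(=O)OC(=O)c1c(Cl)cc(Cl)cc1Cl | intermediate
20 | 3α-angeloyloxy-4α-hydroxy-5βH-eudesman-8-one | C/C=C(/C)C(=O)O[C@@H]1CC[C@]2(C)CC(=O)[C@@H](C(C)C)C[C@@H]2[C@]1(C)O | intermediate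
21 | (3R,4S,5S,7R,10R)-3α-angeloyloxy-4α-acetoxy-5βH-eudesman-8-one | C/C=C(/C)C(=O)O[C@@H]1CC[C@]2(C)CC(=O)[C@@H](C(C)C)C[C@@H]2[C@]1(C)OC(C)=O | target

**Step count**

Total: 13 steps. Longest linear sequence: 12 steps (steps 1–7 and 9–13); step 8 is a one-step side branch.

**Steps most likely to fail, with fallbacks**

Step 1 (proposed new method). Under Lewis acid activation the head-to-head regiocontrol of the allene addition may be lost, facial discrimination may be poor, or the allene may oligomerize. Fallback with known chemistry, setting out from 1 and 2: direct irradiation without Lewis acid (hν > 300 nm, CH2Cl2, −78 °C) should give the racemic cis-fused head-to-head adduct F1. Addition of lithiated (S)-N,S-dimethyl-S-phenylsulfoximine (n-BuLi, THF, −78 °C) from the convex face should give the β-hydroxysulfoximine F2 from the (1S,6R) ketone and its diastereomer F3 from the (1R,6S) ketone, separable by chromatography. Thermolysis of F2 (toluene, 110 °C) should release enantiopure ketone and return to the route at 3.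

Step 10 (key step). The hindered C5 radical may be quenched by hydrogen-atom transfer before ring closure, or conformational control of the ring fusion may erode. Fallback, setting out from 9: two polar one-carbon homologations that migrate C5 with retention, so the cis fusion set in step 1 is kept. Diazomethane (Et2O/MeOH, 0 °C), in which the more substituted α-carbon of a cyclobutanone migrates preferentially, should give the cis-hydrindan-2-one acetonide F4 (C8 ketone flanked by C6H2 and C9H2). Sc(OTf)3-catalysed insertion of 1-diazo-2-methylpropane (toluene, −78 °C), with migration of the less hindered C6 methylene rather than the neopentyl C9, followed by DBU equilibration at C7, should return to the route at 16.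

Step 13. Forcing acetylation of the tertiary alcohol next to the angelate may cause angeloyl migration, Z-to-E isomerization or elimination. Fallback, setting out from 17 and reversing the order of acylation: trimethyl orthoacetate with PPTS (CH2Cl2, rt) should give the cyclic orthoacetate F5. Mild aqueous acid (AcOH/H2O, rt) opens cyclic orthoesters of cis-diols to the axial ester, here the tertiary 4α-acetate with the equatorial 3α-OH free, F6. Yamaguchi-type angeloylation of F6 with 18 (2,4,6-trichlorobenzoyl chloride, Et3N, toluene, 80 °C) comes back to the route at 21.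

**Further compounds**

F1 | step 1 | racemic cis-6-methyl-8-methylidenebicyclo[4.2.0]octan-2-one | O=C1CCCC2(C)CC(=C)C12
F2 | step 1 | β-hydroxysulfoximine from the (1S,6R) ketone and the (S)-sulfoximine (CH2S on the β face of C4) | O[C@]1(C[S@@](=O)(=NC)c2ccccc2)CCC[C@]2(C)CC(=C)[C@@H]21
F3 | step 1 | diastereomeric β-hydroxysulfoximine from the (1R,6S) ketone and the (S)-sulfoximine | O[C@@]1(C[S@@](=O)(=NC)c2ccccc2)CCC[C@@]2(C)CC(=C)[C@H]21
F4 | step 10 | cis-hydrindan-2-one acetonide (C8 ketone flanked by C6H2 and C9H2) | CC1(C)O[C@@H]2CC[C@]3(C)CC(=O)C[C@@H]3[C@]2(C)O1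
F5 | step 13 | cyclic methyl orthoacetate of 17 (orthoester carbon as a mixture) | COC1(C)O[C@@H]2CC[C@]3(C)CC(=O)[C@@H](C(C)C)C[C@@H]3[C@]2(C)O1
F6 | step 13 | 4α-acetoxy-3α-hydroxy-5βH-eudesman-8-one | O[C@@H]1CC[C@]2(C)CC(=O)[C@@H](C(C)C)C[C@@H]2[C@]1(C)OC(C)=O
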